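**Plan**

- Retrosynthesis: the aryl C8–prenyl bond is cut first and traced back to the 5-O-prenyl ether (Claisen–Cope relay). The pyranone is then contracted by taking C3 out from between C2 and C4, which gives a 2-(iodomethyl)-2-phenylbenzofuran-3-one. Last, the C2–CH2I bond, the O1–C2 bond and the two O–prenyl bonds are cut.
- Forward: aryl benzyl ketone → bis-O-prenylation → five-membered furanone closed at O1–C2 → C2 quaternised with CH2I → one-carbon radical ring expansion to the six-membered pyranone → prenyl relay O5→C6→C8.
- Enabling feature: the C4 aryl ketone is directly bonded to C2, which carries both the ring oxygen O1 and the phenyl group. A radical 1,2-acyl shift therefore ends in a planar C2 radical stabilised by Ph and O1; this drives the furanone-to-pyranone ring growth and lets a racemic quaternary precursor converge.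
- Stereochemistry: the only stereocentre (C2, S) is set in the ring expansion by enantioselective hydrogen-atom transfer from a chiral thiol. The last step is non-basic and does not touch C2.
- The O-prenyl groups are the only protecting groups; the 5-O-prenyl/C4=O chelate finally delivers the C8 prenyl group and frees the 5-OH.

Key step: step 4

Remark: ketone 1 is taken as a catalogue compound. The sense of induction of the thiol catalyst cannot be predicted, so the catalyst antipode that gives the S product is to be selected by screening. Prenyl = 3-methylbut-2-en-1-yl.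

**Route**

Step 1
Reactants: 1 2-phenyl-1-(2,4,6-trihydroxyphenyl)ethan-1-one; 2 prenyl bromide
Product: 3 1-[2-hydroxy-4,6-bis(prenyloxy)phenyl]-2-phenylethan-1-one
Conditions: 2 (2.2 equiv), K2CO3, acetone, reflux
Reagents that add atoms: prenyl bromide (compound 2), CC(C)=CCBr
Why: Williamson ether synthesis; the para-OH and one ortho-OH are alkylated, and the remaining ortho-OH is then locked in a hydrogen bond to the ketone and should resist K2CO3, so alkylation should stop at the bis-ether.

Step 2
Reactants: 3 1-[2-hydroxy-4,6-bis(prenyloxy)phenyl]-2-phenylethan-1-one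
Product: 5 2-phenyl-4,6-bis(prenyloxy)-1-benzofuran-3(2H)-one (racemic, C2 enolisable), via α-chloro ketone 4 (not isolated)
Conditions: LiHMDS (2.2 equiv), THF, −78 °C; cannulate into NCS (1.05 equiv), THF, −78 °C → rt; aq. NH4Cl, under argon
Reagents that add atoms: none
Why: the phenoxide/enolate dianion is C-chlorinated by NCS (enolate α-halogenation, alkenes inert under these basic aprotic conditions), and on warming the phenoxide displaces the benzylic α-keto chloride 5-exo-tet (intramolecular Williamson closure of an α-halo-2′-hydroxy ketone to a coumaranone); the new C2 centre is racemic and labile, which does not matter.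

Step 3
Reactants: 5 2-phenyl-4,6-bis(prenyloxy)-1-benzofuran-3(2H)-one; 6 diiodomethane
Product: 7 rac-2-(iodomethyl)-2-phenyl-4,6-bis(prenyloxy)-1-benzofuran-3(2H)-one
Conditions: NaH, THF, 0 °C; CH2I2 (5 equiv), 0 → 40 °C
Reagents that add atoms: diiodomethane (compound 6), ICI
Why: C-alkylation of the sodium enolate of a 2-aryl-3-coumaranone with a soft electrophile in a weakly polar solvent, as used to make substrates for the Dowd–Beckwith reaction; excess CH2I2 should suppress bridging of two enolates, and the quaternary centre is formed racemic on purpose.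

Step 4
Reactants: 7 rac-2-(iodomethyl)-2-phenyl-4,6-bis(prenyloxy)-1-benzofuran-3(2H)-one
Product: 11 (2S)-2-phenyl-5,7-bis(prenyloxy)-2,3-dihydro-4H-chromen-4-one, via primary alkyl radical 8 (not isolated), via cyclopropyloxyl radical 9 (not isolated), via chromanon-2-yl radical 10 (not isolated)
Conditions: (TMS)3SiH (1.3 equiv, syringe pump), chiral cysteine-peptide thiol (β-turn tetrapeptide, 10 mol %), Et3B/air (20 mol %), toluene (0.01 M), 20 °C; neutral work-up
Reagents that add atoms: none
Why: Proposed new method: a silyl radical abstracts iodine from 7, the primary radical 8 adds 3-exo-trig to the C3 aryl-ketone carbonyl, and the cyclopropyloxyl radical 9 opens by β-scission of the old C2–C3 ring bond (1,2-acyl shift) because this gives radical 10, stabilised by the 2-phenyl group and by O1; 10 then takes a hydrogen atom from the chiral thiol, and the thiyl radical is reduced back by the silane (polarity-reversal chain). The closest known reaction types are the Dowd–Beckwith one-carbon ring expansion of α-halomethyl cyclic ketones and thiol-catalysed enantioselective hydrogen-atom transfer to prochiral benzylic radicals; joining them in one chain is new. The six-membered pyranone is not closed by a cyclisation but grows from the five-membered furanone by insertion of the CH2 carbon between C2 and the carbonyl carbon (3-exo-trig addition, then fragmentation). The quaternary centre of racemic 7 is erased in planar radical 10, so both enantiomers converge, and the configuration at C2 is set only by the face on which the peptide thiol delivers hydrogen (catalyst control). The step needs the rearrangement to outrun premature reduction of 8 and a 1,2-phenyl shift, which a low stationary concentration of hydrogen donors and the faster acyl shift should secure, and it needs 10 to be quenched by S–H and not by Si–H, which the polarity match of the electron-rich, hindered radical 10 with the electrophilic thiol should secure. Iodine abstraction should be far faster than silyl or thiyl addition to the trisubstituted prenyl alkenes, and the fast thiyl/silane hydrogen exchange should leave little room for abstraction of the allylic ether C–H bonds.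

Step 5
Reactants: 11 (2S)-2-phenyl-5,7-bis(prenyloxy)-2,3-dihydro-4H-chromen-4-one
Product: 14 (2S)-5-hydroxy-8-prenyl-7-(prenyloxy)-2-phenyl-2,3-dihydro-4H-chromen-4-one, via ortho-dienone 12 (not isolated), via para-dienone 13 (not isolated)
Conditions: Eu(fod)3 (10 mol %), NaHCO3, PhCl, 85 °C
Reagents that add atoms: none
Why: Eu(III)-catalysed aromatic Claisen rearrangement of the carbonyl-chelated 5-O-prenyl ether to C6, then Cope rearrangement of the dienone to C8 and enolisation (para-Claisen–Cope relay, the known reaction type for turning 5-O-prenyl flavonoids into 8-prenyl flavonoids); the unchelated 7-O-prenyl ether should stay, the Cope step must outrun enolisation of dienone 12, and C2 is not involved.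

**Compound list**

1 | 2-phenyl-1-(2,4,6-trihydroxyphenyl)ethan-1-one | O=C(Cc1ccccc1)c1c(O)cc(O)cc1O | starting material
2 | prenyl bromide (1-bromo-3-methylbut-2-ene) | CC(C)=CCBr | starting material
3 | 1-[2-hydroxy-4,6-bis(prenyloxy)phenyl]-2-phenylethan-1-one | O=C(Cc1ccccc1)c1c(O)cc(OCC=C(C)C)cc1OCC=C(C)C | intermediate
4 | 2-chloro-1-[2-hydroxy-4,6-bis(prenyloxy)phenyl]-2-phenylethan-1-one (racemic, present as lithium phenoxide, not isolated) | O=C(C(Cl)c1ccccc1)c1c(O)cc(OCC=C(C)C)cc1OCC=C(C)C | intermediate
5 | 2-phenyl-4,6-bis(prenyloxy)-1-benzofuran-3(2H)-one (racemic) | O=C1C(c2ccccc2)Oc2cc(OCC=C(C)C)cc(OCC=C(C)C)c21 | intermediate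
6 | diiodomethane | ICI | starting material
7 | rac-2-(iodomethyl)-2-phenyl-4,6-bis(prenyloxy)-1-benzofuran-3(2H)-one | O=C1C(CI)(c2ccccc2)Oc2cc(OCC=C(C)C)cc(OCC=C(C)C)c21 | intermediate
8 | [3-oxo-2-phenyl-4,6-bis(prenyloxy)-2,3-dihydro-1-benzofuran-2-yl]methyl radical (not isolated) | [CH2]C1(c2ccccc2)Oc2cc(OCC=C(C)C)cc(OCC=C(C)C)c2C1=O | intermediate
9 | 1a-phenyl-4,6-bis(prenyloxy)-1,1a-dihydrocyclopropa[b][1]benzofuran-6b-yloxyl radical (not isolated) | [O]C12CC1(c1ccccc1)Oc1cc(OCC=C(C)C)cc(OCC=C(C)C)c12 | intermediate
10 | 4-oxo-2-phenyl-5,7-bis(prenyloxy)chroman-2-yl radical (not isolated) | CC(C)=CCOc1cc(OCC=C(C)C)c2c(c1)O[C](c1ccccc1)CC2=O | intermediate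
11 | (2S)-2-phenyl-5,7-bis(prenyloxy)-2,3-dihydro-4H-chromen-4-one | CC(C)=CCOc1cc(OCC=C(C)C)c2c(c1)O[C@H](c1ccccc1)CC2=O | intermediate
12 | (2S)-6-(2-methylbut-3-en-2-yl)-2-phenyl-7-(prenyloxy)-2,3-dihydro-4H-chromene-4,5(6H)-dione (C6 epimers, not isolated) | O=C1C[C@@H](c2ccccc2)OC2=C1C(=O)C(C(C)(C)C=C)C(OCC=C(C)C)=C2 | intermediate
13 | (2S)-2-phenyl-8-prenyl-7-(prenyloxy)-2,3-dihydro-4H-chromene-4,5(8H)-dione (C8 epimers, not isolated) | O=C1C[C@@H](c2ccccc2)OC2=C1C(=O)C=C(OCC=C(C)C)C2CC=C(C)C | intermediate
14 | (2S)-5-hydroxy-8-prenyl-7-(prenyloxy)-2-phenyl-2,3-dihydro-4H-chromen-4-one | CC(C)=CCOc1cc(O)c2c(c1CC=C(C)C)O[C@H](c1ccccc1)CC2=O | target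

**Summary**

Total step count: 5. Longest linear sequence: 5 steps (from 1).

Steps most likely to fail:

1. Step 4. Facial discrimination in the hydrogen-atom transfer may be poor, hydrogen transfer from the silane may compete as an unselective background, or radical 8 may be reduced before it rearranges. Fallback (known chemistry), from 7 back to 11: the Dowd–Beckwith ring expansion is run without asymmetric induction (Bu3SnH by syringe pump, AIBN, benzene, 80 °C) to give racemic 2-phenyl-5,7-bis(prenyloxy)-2,3-dihydro-4H-chromen-4-one F1. F1 is resolved by preparative chromatography on a chiral stationary phase into 11 and (2R)-2-phenyl-5,7-bis(prenyloxy)-2,3-dihydro-4H-chromen-4-one F2. F2 is returned to F1 with catalytic DBU in ethanol, which opens it reversibly to (E)-1-[2-hydroxy-4,6-bis(prenyloxy)phenyl]-3-phenylprop-2-en-1-one F3 and lets it re-close, so that the material is funnelled into 11 over several cycles.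

2. Step 3. The ambident enolate may be alkylated at oxygen (giving the 3-alkoxybenzofuran) in competition with carbon, or one CH2I2 may bridge two enolates. Fallback, from 5 back to 7: the C–C bond is made by a reversible aldol addition in which attack at oxygen is unproductive. Paraformaldehyde and catalytic DBU in THF should give rac-2-(hydroxymethyl)-2-phenyl-4,6-bis(prenyloxy)-1-benzofuran-3(2H)-one F4, and an Appel iodination (PPh3, imidazole, I2, toluene, 80 °C) should then give 7.

3. Step 2. Over-chlorination at the α-carbon or chlorination of the electron-rich ring may precede cyclisation, and the enolisable product may autoxidise. Fallback, from 3 back to 5: no electrophilic halogen is used. The dianion (KHMDS, 2.2 equiv, THF, −78 °C) is hydroxylated with 2-(phenylsulfonyl)-3-phenyloxaziridine to rac-2-hydroxy-1-[2-hydroxy-4,6-bis(prenyloxy)phenyl]-2-phenylethan-1-one F5. The ring is then closed at oxygen by an intramolecular Mitsunobu reaction (PPh3, DIAD, THF, 0 °C) to give 5.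

**Further compounds**

F1 | step 4 | rac-2-phenyl-5,7-bis(prenyloxy)-2,3-dihydro-4H-chromen-4-one | CC(C)=CCOc1cc(OCC=C(C)C)c2c(c1)OC(c1ccccc1)CC2=O
F2 | step 4 | (2R)-2-phenyl-5,7-bis(prenyloxy)-2,3-dihydro-4H-chromen-4-one | CC(C)=CCOc1cc(OCC=C(C)C)c2c(c1)O[C@@H](c1ccccc1)CC2=O
F3 | step 4 | (E)-1-[2-hydroxy-4,6-bis(prenyloxy)phenyl]-3-phenylprop-2-en-1-one | O=C(/C=C/c1ccccc1)c1c(O)cc(OCC=C(C)C)cc1OCC=C(C)C
F4 | step 3 | rac-2-(hydroxymethyl)-2-phenyl-4,6-bis(prenyloxy)-1-benzofuran-3(2H)-one | O=C1C(CO)(c2ccccc2)Oc2cc(OCC=C(C)C)cc(OCC=C(C)C)c21
F5 | step 2 | rac-2-hydroxy-1-[2-hydroxy-4,6-bis(prenyloxy)phenyl]-2-phenylethan-1-one | O=C(C(O)c1ccccc1)c1c(O)cc(OCC=C(C)C)cc1OCC=C(C)C
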